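## Analysis of the target

The target is a daucane-type sesquiterpene ester: a cyclopentane (C1–C5) trans-fused along C1–C5 to a cycloheptene (C1, C5, C6–C10) with a C8=C9 alkene bearing the C8 methyl group. It has five stereocentres in one contiguous block: quaternary C1 (methyl), C4 (tertiary carbinol with isopropyl), C5 (ring-fusion CH), C6 (4-methoxybenzoate) and C10 (allylic carbinol); in the numbering used here they are 1S, 4R, 5S, 6S, 10R. On the five-membered ring the C1 methyl, the C4 hydroxyl and the C5–C6 bond are on one face ("upper face"); C5–H and the C1–C10 bond are on the other, so the fusion is trans. On the seven-membered ring the C6 ester oxygen and the C10 hydroxyl are both on the side of C5–H, trans to the angular methyl; the C10 hydroxyl is anti to that methyl. Sensitive points are the tertiary C4 alcohol, which is β to C6 (dehydration or retro-aldol once C6 is a carbonyl), the neopentyl allylic C10 alcohol, and the aryl ester, which must sit on only one of three oxygens. The difficulty lies in the quaternary C1 flanked by C5 and C10, the trans hydroazulene fusion, and closing a seven-membered ring next to a quaternary carbon. The strategy rests on one feature: the C1–C10 and C5–C6 bonds are anti on adjacent carbons, which is what an (E)-2-methyl-2-enal leaves behind in a Diels–Alder reaction. C2, C3, C4 and the isopropyl methine can come from a 2-methyl diene if the cyclohexene formed is later cut at its alkene and reclosed as a cyclopentene.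

## Retrosynthetic reasoning

**26 to 25 (C8=C9).** The last bond cut is the ring alkene, leading to diene 25 (vinyl on the C10 carbinol, 2-methylallyl on C6); the forward reaction is a ring-closing metathesis to a trisubstituted cycloheptene. A closure at C9–C10 by intramolecular vinylchromium addition was considered first. It needs iodine on C9 cis to C7, and no three-carbon reagent delivers that unit to C6 in one operation, because allyl metals with a halogen at the far terminus react through the halogen-bearing carbon. The known detours are long or do not tolerate the C10 acetal. Cutting at the alkene keeps both arms simple and tolerates the free hydroxyls and the ester.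

**25 to 24, 23 and 21 + 22 (C10 and C9–C10).** C10 is set by reduction of vinyl ketone 24, not by addition to the aldehyde. With C5 as the large group, a Felkin–Anh addition of a vinyl nucleophile to aldehyde 21 should favour the wrong C10 epimer, whereas hydride addition to 24 along the same trajectory gives the right one and can be reinforced by a chiral catalyst. C9–C10 is therefore made by chromium-mediated vinylation of 21 with 22, which tolerates the ester and the free tertiary alcohol; the epimeric carbinols 23 are oxidised to 24.

**21 to 20 and 18 + 19 (aldehyde release, ester).** Aldehyde 21 comes from acetal 20. The 4-methoxybenzoate is put on at the stage of diol 18, where C6–OH is the only secondary hydroxyl (C4–OH is tertiary, C10 is still an acetal). This avoids a late choice between the C6 and C10 hydroxyls.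

**18 to 16 + 17 (C6–C7).** The side chain is attached by adding 17 to β-hydroxy aldehyde 16. The C4 hydroxyl is left free on purpose. As its metal alkoxide it holds the C6 carbonyl oxygen on the C4 side, and the face of the carbonyl towards the C1 methyl is blocked, so the nucleophile should enter anti to C1 and give the 6S carbinol.

**16 to 15, 14 and 13 (C4–O).** The tertiary carbinol is traced to the C3=C4 alkene of homoallylic alcohol 13. The C6 hydroxymethyl group on the upper face directs the epoxidation to that face (14), and hydride opens the epoxide at the secondary C3 (15). This must precede oxidation at C6; otherwise a β,γ-unsaturated aldehyde with an acidic C5–H would result.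

**13 to 12, 11 and 10 (isopropyl).** The isopropyl group comes from the acetyl group of enone 10 by methylenation (11) and hydrogenation of the less substituted alkene of the diene (12). The ring alkene must survive, because it carries the C4 oxygen later.

**10 to 8 and 6 (ring contraction).** The C3–C4 bond of the cyclopentene is an aldol bond: keto aldehyde 8 closes through the ketone enolate onto the aldehyde. 8 is the ozonolysis product of cyclohexene 6; the ring carbon carrying the diene methyl group leaves the ring and becomes the future isopropyl methine. C10 must be masked as its acetal (6) before this, since a free C10 aldehyde would be a second aldol acceptor.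

**5 to 3 + 4 (key disconnection).** Aldehyde 5, the precursor of 6, is the Diels–Alder adduct of enal 3 and diene 4, formed across C1–C2 and C4–C5. The (E) geometry of 3 gives the trans relation of C10 and C6, the chiral oxazaborolidinium catalyst gives the absolute configuration, and the diene methyl group gives the regiochemistry. The facial rule for 2-substituted enals requires the catalyst derived from the (R)-prolinol here (reasoning in step 2).

**3 to 1 + 2.** The enal is the Wittig product of two commercial compounds, one step from commerce.

## Alternatives that were turned down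

**Alternative 1:** Enone–enol ether photocycloaddition, then Grob opening. The disconnection cuts C1–C10 and C5–C6 as a cyclobutane and then C6–C10. In the forward direction, irradiation of 2-mesyloxy-3-methylcyclopentenone A1 with silyl enol ether A2 would give the head-to-tail cyclobutane A3; desilylation would then trigger loss of mesylate with cleavage of C6–C10, giving a cycloheptenone fused to the cyclopentanone.
- For it: it is convergent (two five-membered rings), forms the quaternary C1 without polar matching, and delivers the seven-membered ring with the C10 oxygen in place, which the chosen route has to build from two arms. On that point it is stronger.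
- Against it: the only stereocentre that can bias the cycloaddition is the C8 methyl carbon of A2, remote from both new bonds and later flattened to the sp2 C8, so absolute control is weak. After the fragmentation C5 is sp2, so the trans fusion, the C6 oxygen, the C4 isopropyl carbinol and the C8=C9 unsaturation all still have to be introduced on the bicycle, each with its own facial problem.
- In its place the chosen strategy offers catalyst-controlled C1 and C5 with the C6 carbon already attached.

**Alternative 2:** One-carbon ring expansion of a trans-hydrindanone. The disconnection removes C9 from between C8 and C10. In the forward direction, siloxycyclopropane A4 would be oxidised by FeCl3 in DMF with cleavage of the internal C8–C10 bond, and NaOAc would eliminate HCl to give enone A5.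
- For it: the C10 ketone enolises only towards C8 (C1 is quaternary), so enol ether formation, cyclopropanation and cleavage are regiochemically unambiguous. A5 is one reduction from the target with the ester already on; on endgame brevity it is at least as good as the chosen route.
- Against it: the expansion does not address the hard part. A4 already needs C1, C4, C5 and C6 on a trans-fused bicycle, so a complete stereocontrolled synthesis precedes the key step, and three to four operations are then spent on inserting one carbon in the presence of an ester and a tertiary silyl ether under a Lewis-acidic oxidant.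
- The chosen strategy spends its operations on a contraction instead, but sets the quaternary centre and the fusion at the start from achiral materials.

**Alternative 3:** Rhodium [5+2] of a tethered alkyne and a siloxyvinylcyclopropane. The disconnection cuts C1–C5 and C6–C7. In the forward direction, [Rh(CO)2Cl]2 would convert enyne A6 into bicyclic diene A7, closing both rings at once.
- For it: on step count from the precursor it is the strongest of the four, and it is atom-economical.
- Against it: in A7 the oxygen sits on C9, not C10, and C5 is sp2. A C9-to-C10 oxygen shift with generation of C8=C9, and a face-selective addition across C5=C6 to create the trans fusion and the C6 oxygen, are still required. C1 is set only by induction from the C4 stereocentre through the forming five-membered ring. A6 needs an enantioenriched tertiary propargylic ether, a trisubstituted alkene of defined geometry and a methyl-substituted siloxycyclopropane that must open at the right bond.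
- The chosen strategy is longer, but its stereocentres C1 and C5 come from a catalyst and a defined alkene geometry, and every later step is a standard transformation.

Key step: step 2

Remark on the chemistry: the silyl ether is kept as tert-butyldimethylsilyl and C10 is carried as a dimethyl acetal. Locants C1–C10 always mean the target carbons; "upper face" is the face of the five-membered ring that carries the C1 methyl group.

## Route

Step 1
Reactants: 1 (tert-butyldimethylsilyloxy)acetaldehyde; 2 2-(triphenylphosphoranylidene)propanal
Product: 3 (E)-4-(tert-butyldimethylsilyloxy)-2-methylbut-2-enal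
Conditions: toluene, 80 °C
Reagents that add atoms: none
Why: Wittig reaction of a stabilised formyl ylide; the reversible addition of stabilised ylides gives the (E)-trisubstituted enal, and the product enal is less electrophilic than 1, so a second homologation should be minor.

Step 2
Reactants: 3 (E)-4-(tert-butyldimethylsilyloxy)-2-methylbut-2-enal; 4 isoprene
Product: 5 (1S,6S)-6-[(tert-butyldimethylsilyloxy)methyl]-1,4-dimethylcyclohex-3-ene-1-carbaldehyde
Conditions: (R)-3,3-diphenyl-1-(2-methylphenyl)tetrahydro-1H,3H-pyrrolo[1,2-c][1,3,2]oxazaborole·HNTf2 (20 mol%; from (R)-α,α-diphenylprolinol and tri(2-methylphenyl)boroxine, then HNTf2), 4 (5 equiv), CH2Cl2, −78 → −40 °C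
Reagents that add atoms: none
Why: Catalytic enantioselective Diels–Alder reaction of the kind known for 2-substituted acroleins and (E)-2-methyl-2-enals with simple dienes under protonated oxazaborolidines. Boron binds the formyl oxygen of 3 on the lone pair syn to the formyl hydrogen, which leans on the ring oxygen (C–H···O), so the s-trans enal lies over one phenyl group and 4 adds to the open face in a concerted, asynchronous [4+2] process. The cyclohexene closes by suprafacial addition on both partners, C1–C2 and C4–C5 forming in the same step with the bond at the β-carbon C5 more advanced. C1 is set by the catalyst: the (S)-catalyst is known to give the (S)-aldehyde from 2-methylacrolein and isoprene, the same approach to 3 would give the mirror image of 5, and so the (R)-catalyst is used. C5 is set relative to C1 by the (E) geometry of 3, which is carried into the ring and leaves formyl (C10) and silyloxymethyl (C6) trans. Regiochemistry comes from the diene: the terminus next to the methyl-bearing carbon has the larger HOMO coefficient and bonds to the β-carbon, giving the 1,4 ("para") adduct, the more so under acid catalysis. Endo or exo approach is immaterial because neither diene terminus is substituted, so the step only has to deliver facial and regiochemical control.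

Step 3
Reactants: 5 (1S,6S)-6-[(tert-butyldimethylsilyloxy)methyl]-1,4-dimethylcyclohex-3-ene-1-carbaldehyde
Product: 6 (1S,6S)-6-[(tert-butyldimethylsilyloxy)methyl]-1-(dimethoxymethyl)-1,4-dimethylcyclohex-3-ene
Conditions: MeOSiMe3 (3 equiv), Me3SiOTf (5 mol%), CH2Cl2, −78 °C; pyridine quench
Reagents that add atoms: methoxytrimethylsilane, CO[Si](C)(C)C
Why: Noyori acetalisation; the silyl triflate activates the aldehyde and disiloxane formation drives the exchange, while the aprotic medium at −78 °C leaves the primary silyl ether and the alkene untouched. The acetal masks C10 for the ozonolysis and the aldol.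

Step 4
Reactants: 6 (1S,6S)-6-[(tert-butyldimethylsilyloxy)methyl]-1-(dimethoxymethyl)-1,4-dimethylcyclohex-3-ene
Product: 8 (3S,4S)-4-[(tert-butyldimethylsilyloxy)methyl]-3-(dimethoxymethyl)-3-methyl-6-oxoheptanal, via secondary ozonide 7 (not isolated)
Conditions: O3, CH2Cl2, −78 °C (to first excess); then PPh3, −78 °C → rt
Reagents that add atoms: ozone, [O-][O+]=O
Why: Ozonolysis with reductive work-up; the trisubstituted alkene is the only group that reacts with ozone at −78 °C. The cleavage turns the former diene CH into the aldehyde (future C3) and the methyl-bearing carbon into the methyl ketone (future isopropyl methine); C1 and C5 are not touched.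

Step 5
Reactants: 8 (3S,4S)-4-[(tert-butyldimethylsilyloxy)methyl]-3-(dimethoxymethyl)-3-methyl-6-oxoheptanal
Product: 10 acetylcyclopentene (4-acetyl-5-[(tert-butyldimethylsilyloxy)methyl]-1-(dimethoxymethyl)-1-methylcyclopent-3-ene; C3=C4; C1 and C5 as in 5), via aldol adduct 9 (not isolated)
Conditions: KOH (0.2 equiv), MeOH, 0 °C → rt
Reagents that add atoms: none
Why: Intramolecular aldol condensation; the ketone enolate on the inner methylene (future C4) adds to the more electrophilic aldehyde (future C3) in a five-membered closure and E1cB loss of water gives the conjugated enone. The enolate of the neopentyl aldehyde would have to attack the ketone and form a tetrasubstituted alkene, and the methyl enolate a seven-membered ring.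

Step 6
Reactants: 10 acetylcyclopentene
Product: 11 diene (4-(prop-1-en-2-yl) analogue of 10)
Conditions: Ph3PCH3Br, KOt-Bu, THF, 0 °C → rt
Reagents that add atoms: methyltriphenylphosphonium bromide, C[P+](c1ccccc1)(c1ccccc1)c1ccccc1.[Br-]
Why: Wittig methylenation of the conjugated methyl ketone; the non-stabilised ylide adds 1,2 and no stereocentre is involved.

Step 7
Reactants: 11 diene
Product: 12 isopropylcyclopentene (4-isopropyl-5-[(tert-butyldimethylsilyloxy)methyl]-1-(dimethoxymethyl)-1-methylcyclopent-3-ene)
Conditions: H2 (1 atm), RhCl(PPh3)3 (5 mol%), benzene, rt
Reagents that add atoms: none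
Why: Homogeneous hydrogenation with Wilkinson's catalyst, which discriminates strongly by alkene substitution and adds hydrogen 1,2; the 1,1-disubstituted isopropenyl alkene should be reduced and the trisubstituted ring alkene next to C5 left.

Step 8
Reactants: 12 isopropylcyclopentene
Product: 13 homoallylic alcohol (5-(hydroxymethyl)-4-isopropyl-1-(dimethoxymethyl)-1-methylcyclopent-3-ene)
Conditions: Bu4NF, THF, 0 °C → rt
Reagents that add atoms: none
Why: Fluoride-induced cleavage of the silyl ether; acetal and alkene are inert.

Step 9
Reactants: 13 homoallylic alcohol
Product: 14 epoxy alcohol (3,4-epoxide on the upper face, cis to the C5 hydroxymethyl group)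
Conditions: VO(acac)2 (5 mol%), t-BuOOH (1.5 equiv, decane), CH2Cl2, 0 °C → rt
Reagents that add atoms: tert-butyl hydroperoxide, CC(C)(C)OO
Why: Hydroxyl-directed epoxidation; the homoallylic alkoxide and the peroxide bind pentavalent vanadium together, so oxygen is delivered to C3=C4 from the face of the C6 hydroxymethyl group. This sets the C4–O bond cis to C6 and to the C1 methyl group against the steric preference of an undirected peracid.

Step 10
Reactants: 14 epoxy alcohol
Product: 15 diol (C4 tertiary alcohol, C6 primary alcohol, C10 dimethyl acetal; 1S,4R,5S)
Conditions: LiAlH4, THF, 0 → 65 °C; aq. NaOH work-up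
Reagents that add atoms: none
Why: SN2 opening of the trisubstituted epoxide by hydride at the secondary carbon C3, which becomes a methylene group; the tertiary C4–O bond is kept with its configuration.

Step 11
Reactants: 15 diol
Product: 16 β-hydroxy aldehyde (C6 aldehyde, C4 tertiary alcohol)
Conditions: Dess–Martin periodinane, NaHCO3, CH2Cl2, 0 °C → rt; used crude
Reagents that add atoms: none
Why: Dess–Martin oxidation of the primary alcohol; the tertiary hydroxyl cannot be oxidised, and the buffered, base-free medium avoids epimerisation at C5, dehydration and retro-aldol cleavage.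

Step 12
Reactants: 16 β-hydroxy aldehyde; 17 2-methylallylmagnesium chloride
Product: 18 homoallylic diol (6S secondary alcohol carrying the 2-methylallyl group, C4 tertiary alcohol, C10 acetal)
Conditions: 17 (3 equiv), THF/CH2Cl2, −78 °C; aq. NH4Cl
Reagents that add atoms: none
Why: Grignard addition under Cram-chelate control; the first equivalent makes the C4 magnesium alkoxide, which binds the C6 carbonyl oxygen in a six-membered chelate and fixes it on the C4 side. The carbonyl face towards the C1 methyl group is blocked, so the allyl group should enter anti to C1 and give the 6S carbinol.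

Step 13
Reactants: 18 homoallylic diol; 19 4-methoxybenzoyl chloride
Product: 20 C6 4-methoxybenzoate (C4 alcohol free, C10 acetal)
Conditions: 19 (1.5 equiv), Et3N, DMAP (0.2 equiv), CH2Cl2, 0 °C → rt
Reagents that add atoms: none
Why: DMAP-catalysed acylation; only the secondary C6 hydroxyl can react, because C4–OH is tertiary and hindered and C10 is still an acetal.

Step 14
Reactants: 20 C6 4-methoxybenzoate
Product: 21 C10 aldehyde
Conditions: PPTS (0.2 equiv), acetone/H2O (9:1), 45 °C
Reagents that add atoms: water, O
Why: Acid-catalysed hydrolysis of the acyclic acetal through the oxocarbenium ion; the aryl ester, the tertiary alcohol and the 1,1-disubstituted alkene tolerate the pyridinium acid. C10 lies on the lower face and cannot form a lactol with the C4 or C6 oxygens on the upper face.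

Step 15
Reactants: 21 C10 aldehyde; 22 vinyl bromide
Product: 23 C10 vinyl carbinols (both C10 epimers, carried on together)
Conditions: CrCl2 (6 equiv), NiCl2 (2 mol%), 22 (5 equiv), DMF, rt
Reagents that add atoms: none
Why: Nozaki–Hiyama–Kishi reaction; zerovalent nickel inserts into the C–Br bond, the vinyl group passes to trivalent chromium and the vinylchromium adds to the aldehyde only, leaving the ester and the free tertiary hydroxyl alone. This forms C9–C10; the C10 configuration is not relied on here because it is reset in steps 16 and 17.

Step 16
Reactants: 23 C10 vinyl carbinols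
Product: 24 vinyl ketone (C10 ketone)
Conditions: Dess–Martin periodinane, NaHCO3, CH2Cl2, 0 °C; used at once
Reagents that add atoms: none
Why: Dess–Martin oxidation of the secondary allylic alcohol; both epimers converge on one ketone, and the tertiary alcohol and ester are inert.

Step 17
Reactants: 24 vinyl ketone
Product: 25 (10R)-vinyl carbinol
Conditions: (S)-1-methyl-3,3-diphenyltetrahydro-1H,3H-pyrrolo[1,2-c][1,3,2]oxazaborole (0.5 equiv), catecholborane (3 equiv), toluene, −78 → −40 °C
Reagents that add atoms: none
Why: Corey–Bakshi–Shibata reduction; the ketone binds the catalyst boron anti to its larger substituent (quaternary C1, vinyl as the small group), and the (S)-catalyst then delivers hydride to the face that gives the 10R carbinol. Felkin–Anh attack anti to C5 points the same way, and catecholborane at low temperature should not hydroborate the alkenes.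

Step 18
Reactants: 25 (10R)-vinyl carbinol
Product: 26 target, (1S,4R,5S,6S,10R)-4,10-dihydroxy-4-isopropyl-1,8-dimethylbicyclo[5.3.0]dec-8-en-6-yl 4-methoxybenzoate (entry numbering)
Conditions: second-generation Grubbs catalyst RuCl2(=CHPh)(H2IMes)(PCy3) (10 mol%), CH2Cl2 (2 mM), 40 °C
Reagents that add atoms: none
Why: Ring-closing metathesis; the ruthenium carbene loads on the monosubstituted vinyl group and closes onto the 1,1-disubstituted alkene with loss of ethylene. The new C8=C9 alkene is necessarily cis in the seven-membered ring, and free hydroxyls and the ester are tolerated.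

## Compound list

1 | (tert-butyldimethylsilyloxy)acetaldehyde | CC(C)(C)[Si](C)(C)OCC=O | starting material
2 | 2-(triphenylphosphoranylidene)propanal | CC(C=O)=P(c1ccccc1)(c1ccccc1)c1ccccc1 | starting material
3 | (E)-4-(tert-butyldimethylsilyloxy)-2-methylbut-2-enal | O=C/C(C)=C/CO[Si](C)(C)C(C)(C)C | intermediate
4 | isoprene (2-methylbuta-1,3-diene) | C=CC(C)=C | starting material
5 | (1S,6S)-6-[(tert-butyldimethylsilyloxy)methyl]-1,4-dimethylcyclohex-3-ene-1-carbaldehyde (formyl and silyloxymethyl trans) | O=C[C@@]1(C)CC=C(C)C[C@@H]1CO[Si](C)(C)C(C)(C)C | intermediate
6 | (1S,6S)-6-[(tert-butyldimethylsilyloxy)methyl]-1-(dimethoxymethyl)-1,4-dimethylcyclohex-3-ene | COC(OC)[C@@]1(C)CC=C(C)C[C@@H]1CO[Si](C)(C)C(C)(C)C | intermediate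
7 | secondary ozonide of 6 (1,2,4-trioxolane across the former alkene carbons; both bridgehead arrangements) | COC(OC)[C@@]1(C)CC2OOC(C)(O2)C[C@@H]1CO[Si](C)(C)C(C)(C)C | intermediate
8 | (3S,4S)-4-[(tert-butyldimethylsilyloxy)methyl]-3-(dimethoxymethyl)-3-methyl-6-oxoheptanal | COC(OC)[C@@](C)(CC=O)[C@@H](CO[Si](C)(C)C(C)(C)C)CC(C)=O | intermediate
9 | aldol adduct: 4-acetyl-3-hydroxy cyclopentane (C3 and C4 as formed, C1 and C5 as in 5) | COC(OC)[C@@]1(C)CC(O)C(C(C)=O)[C@@H]1CO[Si](C)(C)C(C)(C)C | intermediate
10 | acetylcyclopentene: 4-acetyl-5-[(tert-butyldimethylsilyloxy)methyl]-1-(dimethoxymethyl)-1-methylcyclopent-3-ene | COC(OC)[C@@]1(C)CC=C(C(C)=O)[C@@H]1CO[Si](C)(C)C(C)(C)C | intermediate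
11 | diene: 4-(prop-1-en-2-yl)-5-[(tert-butyldimethylsilyloxy)methyl]-1-(dimethoxymethyl)-1-methylcyclopent-3-ene | COC(OC)[C@@]1(C)CC=C(C(C)=C)[C@@H]1CO[Si](C)(C)C(C)(C)C | intermediate
12 | 4-isopropyl-5-[(tert-butyldimethylsilyloxy)methyl]-1-(dimethoxymethyl)-1-methylcyclopent-3-ene | COC(OC)[C@@]1(C)CC=C(C(C)C)[C@@H]1CO[Si](C)(C)C(C)(C)C | intermediate
13 | homoallylic alcohol: 5-(hydroxymethyl)-4-isopropyl-1-(dimethoxymethyl)-1-methylcyclopent-3-ene | COC(OC)[C@@]1(C)CC=C(C(C)C)[C@@H]1CO | intermediate
14 | epoxy alcohol: 3,4-epoxide of 13, oxygen cis to the hydroxymethyl group | COC(OC)[C@@]1(C)C[C@@H]2O[C@]2(C(C)C)[C@@H]1CO | intermediate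
15 | diol: (1S,4R,5S)-5-(hydroxymethyl)-4-isopropyl-1-(dimethoxymethyl)-1-methylcyclopentan-4-ol (target locants) | COC(OC)[C@@]1(C)CC[C@@](O)(C(C)C)[C@@H]1CO | intermediate
16 | β-hydroxy aldehyde: C6 aldehyde of 15 | COC(OC)[C@@]1(C)CC[C@@](O)(C(C)C)[C@@H]1C=O | intermediate
17 | 2-methylallylmagnesium chloride | C=C(C)C[Mg]Cl | starting material
18 | homoallylic diol: (6S)-carbinol with 2-methylallyl on C6, C4 tertiary alcohol, C10 dimethyl acetal | COC(OC)[C@@]1(C)CC[C@@](O)(C(C)C)[C@@H]1[C@@H](O)CC(C)=C | intermediate
19 | 4-methoxybenzoyl chloride | COc1ccc(C(Cl)=O)cc1 | starting material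
20 | C6 4-methoxybenzoate of 18 | COC(OC)[C@@]1(C)CC[C@@](O)(C(C)C)[C@@H]1[C@@H](OC(=O)c1ccc(OC)cc1)CC(C)=C | intermediate
21 | C10 aldehyde (C6 4-methoxybenzoate, C4 alcohol) | O=C[C@@]1(C)CC[C@@](O)(C(C)C)[C@@H]1[C@@H](OC(=O)c1ccc(OC)cc1)CC(C)=C | intermediate
22 | vinyl bromide (bromoethene) | C=CBr | starting material
23 | C10 vinyl carbinols (both C10 epimers) | C=CC(O)[C@@]1(C)CC[C@@](O)(C(C)C)[C@@H]1[C@@H](OC(=O)c1ccc(OC)cc1)CC(C)=C | intermediate
24 | vinyl ketone (C10 ketone) | C=CC(=O)[C@@]1(C)CC[C@@](O)(C(C)C)[C@@H]1[C@@H](OC(=O)c1ccc(OC)cc1)CC(C)=C | intermediate
25 | (10R)-vinyl carbinol | C=C[C@@H](O)[C@@]1(C)CC[C@@](O)(C(C)C)[C@@H]1[C@@H](OC(=O)c1ccc(OC)cc1)CC(C)=C | intermediate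
26 | target CNP0211568.1 | COc1ccc(C(=O)O[C@H]2CC(C)=C[C@@H](O)[C@@]3(C)CC[C@@](O)(C(C)C)[C@H]23)cc1 | target

## Step count and least certain steps

Total: 18 steps. Longest linear sequence: 18 steps (1 to 26); 2, 4, 17, 19 and 22 enter as purchased materials.

**Step 2 (key step).** A β-substituted 2-methyl enal is a slow dienophile. The most likely failure is a sluggish catalysed pathway that lets an uncatalysed or achiral-acid pathway and diene oligomerisation compete, which erodes enantioselectivity. The sense of induction is assumed by analogy with 2-methylacrolein and should be confirmed on 5 before going on; if it were opposite, the antipodal catalyst is the remedy. Fallback by resolution, from 3 and 4 back to 5: the cycloaddition is run with Me2AlCl (CH2Cl2, −78 °C) to give the racemic trans aldehyde F1. Condensation with (1R,2R)-N,N′-dimethyl-1,2-diphenylethane-1,2-diamine (molecular sieves, Et2O) gives two diastereomeric imidazolidines, of which the aminal of the (1S,6S) aldehyde F2 is separated by chromatography. Brief hydrolysis with aqueous oxalic acid returns 5.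

**Step 7.** The hydrogenation may not stop at the isopropenyl group: over-reduction of the ring alkene, or 1,4-addition or isomerisation to the tetrasubstituted alkene, would remove the handle for the C4 oxygen. Fallback with the order changed, from 11 to 14: Bu4NF gives the dienol F3. VO(acac)2 with t-BuOOH epoxidises the ring alkene, which is the homoallylic and more electron-rich one, to the vinyl epoxide F4. Diimide (2-nitrobenzenesulfonyl hydrazide, Et3N) then reduces the now isolated 1,1-disubstituted alkene to give 14.

**Step 9.** Delivery from a homoallylic hydroxyl is less rigid than from an allylic one, so facial selectivity may be poor, or the Lewis-acidic metal may open the epoxide. Fallback by a ring-enforced route, from 13 to 15: Boc2O with DMAP gives the tert-butyl carbonate F5. IBr (toluene, −80 °C) gives the iodo carbonate F6 by anti addition; the carbonate oxygen can only enter C4 cis to C6 in the fused six-membered ring. Bu3SnH with AIBN removes iodine to give the cyclic carbonate F7, and K2CO3 in MeOH gives 15.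

**Step 12.** If the alkoxide chelate does not control the very fast allyl Grignard addition, open-chain attack would give the C6 epimer; retro-aldol cleavage of the alkoxide is the second risk. Fallback by reagent control, from 16 to 18: Brown allylboration with the B-(2-methylallyl)diisopinocampheylborane made from (−)-B-methoxydiisopinocampheylborane and 17 (Et2O, −78 °C, ethanolamine work-up). This reagent adds to the Si face of aldehydes, which here is the face that gives 6S. No new isolated compound is involved.

**Step 17.** The hindered ketone may be reduced slowly, so that conjugate reduction or polymerisation of the vinyl ketone competes, or catalyst and substrate preferences may not reinforce each other as assumed. Fallback with ring closure first, from 24 to 26: ring-closing metathesis of 24 (second-generation Grubbs catalyst, toluene, 80 °C) gives the cycloheptenone F8. LiBH(s-Bu)3 (THF, −78 °C) should attack C10 from the open side anti to C5 and place the hydroxyl anti to the angular methyl group, giving 26; the β,β-disubstituted enone disfavours 1,4-reduction.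

## Further compounds

F1 | step 2 | racemic trans-6-[(tert-butyldimethylsilyloxy)methyl]-1,4-dimethylcyclohex-3-ene-1-carbaldehyde | O=CC1(C)CC=C(C)CC1CO[Si](C)(C)C(C)(C)C
F2 | step 2 | (4R,5R)-1,3-dimethyl-4,5-diphenylimidazolidine aminal of 5 | CN1[C@H](c2ccccc2)[C@@H](c2ccccc2)N(C)C1[C@@]1(C)CC=C(C)C[C@@H]1CO[Si](C)(C)C(C)(C)C
F3 | step 7 | dienol: 5-(hydroxymethyl)-4-(prop-1-en-2-yl)-1-(dimethoxymethyl)-1-methylcyclopent-3-ene | COC(OC)[C@@]1(C)CC=C(C(C)=C)[C@@H]1CO
F4 | step 7 | vinyl epoxide: 3,4-epoxide of F3, oxygen cis to the hydroxymethyl group | COC(OC)[C@@]1(C)C[C@@H]2O[C@]2(C(C)=C)[C@@H]1CO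
F5 | step 9 | tert-butyl carbonate of 13 | COC(OC)[C@@]1(C)CC=C(C(C)C)[C@@H]1COC(=O)OC(C)(C)C
F6 | step 9 | iodo carbonate: cyclic carbonate across the C4 and C6 oxygens, iodine on C3 trans to the C4 oxygen | COC(OC)[C@@]1(C)C[C@@H](I)[C@]2(C(C)C)OC(=O)OC[C@H]12
F7 | step 9 | cyclic carbonate of 15 | COC(OC)[C@@]1(C)CC[C@]2(C(C)C)OC(=O)OC[C@H]12
F0 | step 12 | none | none
F8 | step 17 | cycloheptenone: 10-oxo analogue of 26 | COc1ccc(C(=O)O[C@H]2CC(C)=CC(=O)[C@@]3(C)CC[C@@](O)(C(C)C)[C@H]23)cc1
A1 | alternative 1 | 2-(methanesulfonyloxy)-3-methylcyclopent-2-en-1-one | CC1=C(OS(C)(=O)=O)C(=O)CC1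
A2 | alternative 1 | (R)-trimethyl[(4-methylcyclopent-1-en-1-yl)oxy]silane | C[C@@H]1CC=C(O[Si](C)(C)C)C1
A3 | alternative 1 | tricyclic cyclobutane (C5 mesylate, C10 trimethylsilyl ether, C4 ketone) | O=C1CC[C@]2(C)[C@@]3(O[Si](C)(C)C)C[C@H](C)C[C@H]3[C@]12OS(C)(=O)=O
A4 | alternative 2 | siloxycyclopropane on the trans-hydrindane (C8–C9–C10 cyclopropane, C10 trimethylsilyl ether, C4 triethylsilyl ether, C6 4-methoxybenzoate; cyclopropane face not specified) | COc1ccc(C(=O)O[C@H]2CC4(C)CC4(O[Si](C)(C)C)[C@@]3(C)CC[C@@](O[Si](CC)(CC)CC)(C(C)C)[C@H]23)cc1
A5 | alternative 2 | 10-oxo anisate (C4 triethylsilyl ether) | COc1ccc(C(=O)O[C@H]2CC(C)=CC(=O)[C@@]3(C)CC[C@@](O[Si](CC)(CC)CC)(C(C)C)[C@H]23)cc1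
A6 | alternative 3 | tethered enyne with siloxyvinylcyclopropane (C4 triethylsilyl ether, C9 tert-butyldimethylsilyl ether; alkene geometry and cyclopropane configuration not specified) | C#C[C@](O[Si](CC)(CC)CC)(C(C)C)CCC(C)=CC1(O[Si](C)(C)C(C)(C)C)CC1C
A7 | alternative 3 | bicyclic 5-ene with C9 silyl enol ether and quaternary C1 | C[C@@H]1CC=C2[C@](O[Si](CC)(CC)CC)(C(C)C)CC[C@]2(C)C=C1O[Si](C)(C)C(C)(C)C
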